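**Plan**

1. Carotenoid numbering is used: ring A is the β-ring (C1–C6, palmitate on O3), ring B the ε-ring (C1'–C6', myristate on O3'). The retrosynthesis first cuts the two ester C–O bonds and then, in one operation, C14–C15, C15'–C14', C13–C20 and C13'–C20'.
2. The chain itself offers this cut: the unbranched C15=C15' ethene lies between two E-trisubstituted alkenes, C13=C14 and C13'=C14', whose methyl groups C20 and C20' sit on the carbons remote from the centre. That is the imprint of a syn-methylmetalated terminal alkyne joined to a two-carbon dihalide; neither ring takes part.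
3. Each C18 tetraenyne is cut once more in the same way (C9–C19 with C10–C11, C9'–C19' with C10'–C11') to a C13 dienyne, Me3Al and a C4 bromoenyne; the dienynes come from methyl ketones.
4. Forward: no ring is built; ring A comes from ketoisophorone, ring B from racemic α-ionone. The ring A chain grows by C6–C7 (Heck reaction) and C10–C11, the ring B chain by C10'–C11', the halves meet at C15/C15', and the esters go on last, O3' before O3.
5. Stereochemistry: C3 from an enzymatic C=C reduction of ketoisophorone followed by a substrate-controlled ketone reduction. C3' and C6' come from a trans-selective hydride reduction of racemic 3-oxo-α-ionone acetal and a lipase resolution. Every chain alkene is E through syn-carbometalation, E-haloalkenes and stereoretentive couplings.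

Key step: step 19

Remark: in step 14 the lipase is taken to acetylate the (3S,6S)-alcohol (CH2–CMe2 arm as the large group in the usual size rule for secondary alcohols) and to leave the (3R,6R)-alcohol; (E)-1-bromo-2-iodoethene is made in step 1 because its supply is not assured.

**Linchpins**

Step 1
Reactants: 1 acetylene
Product: 2 (E)-1-bromo-2-iodoethene
Conditions: IBr, 48% aq. HBr, 0 °C, acetylene bubbled in
Reagents that add atoms: iodine monobromide, BrI
Why: Electrophilic anti-addition of iodine monobromide to the alkyne through a bridged iodonium ion places Br and I on opposite sides, so only the E-dihaloethene should form (halogenation of an alkyne).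

Step 2
Reactants: 2 (E)-1-bromo-2-iodoethene; 3 ethynyltrimethylsilane
Product: 6 (E)-(4-bromobut-3-en-1-yn-1-yl)trimethylsilane, via lithium trimethylsilylacetylide 4 (not isolated), via bromo(trimethylsilylethynyl)zinc 5 (not isolated)
Conditions: 3, n-BuLi, THF, −78 °C; ZnBr2, 0 °C; then 2 (slight excess), Pd(PPh3)4 (cat.), THF, 0 °C to rt
Reagents that add atoms: none
Why: Negishi alkynyl–alkenyl coupling in which zerovalent palladium inserts into the C–I bond far faster than into C–Br, so one alkynyl group is transferred at the iodide end with retention of the E geometry.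

**Ring A half**

Step 3
Reactants: 7 ketoisophorone
Product: 8 (6R)-levodione
Conditions: ene-reductase OYE1 (old yellow enzyme), NADP+ (cat.), glucose dehydrogenase, D-glucose, phosphate buffer pH 7, 30 °C
Reagents that add atoms: none
Why: Flavin-dependent ene-reductase catalysis (biocatalytic conjugate reduction) adds hydride and proton trans across the enedione C=C inside the chiral active site, which sets the methyl-bearing centre as 6R, while glucose dehydrogenase recycles the nicotinamide cofactor.

Step 4
Reactants: 8 (6R)-levodione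
Product: 9 (4R,6R)-actinol
Conditions: LiBH(s-Bu)3 (1.05 equiv), THF, −78 °C; H2O
Reagents that add atoms: none
Why: Chemo- and diastereoselective hydride reduction: the bulky borohydride reaches only the unhindered C4 carbonyl and attacks it equatorially, away from the axial C2 methyl group, so the axial 4R alcohol trans to the equatorial 6-methyl group should result.

Step 5
Reactants: 9 (4R,6R)-actinol
Product: 10 (4R,6R)-4-(tert-butyldiphenylsilyloxy)-2,2,6-trimethylcyclohexan-1-one
Conditions: t-BuPh2SiCl, imidazole, DMAP (cat.), DMF, 40 °C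
Reagents that add atoms: tert-butyl(chloro)diphenylsilane, CC(C)(C)[Si](Cl)(c1ccccc1)c1ccccc1
Why: Imidazole-promoted silylation of the secondary alcohol gives a silyl ether that tolerates amide bases, palladium catalysis and trimethylaluminium in the later steps.

Step 6
Reactants: 10 (4R,6R)-4-(tert-butyldiphenylsilyloxy)-2,2,6-trimethylcyclohexan-1-one
Product: 12 (4R)-4-(tert-butyldiphenylsilyloxy)-2,6,6-trimethylcyclohex-1-en-1-yl trifluoromethanesulfonate, via lithium enolate 11 (not isolated)
Conditions: LiN(i-Pr)2, THF, −78 to 0 °C; PhNTf2, −78 °C to rt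
Reagents that add atoms: N-phenylbis(trifluoromethanesulfonimide), O=S(=O)(N(c1ccccc1)S(=O)(=O)C(F)(F)F)C(F)(F)F
Why: Enolate O-triflation: C6 carries the only α-hydrogen (C2 is quaternary), so deprotonation and trapping give a single tetrasubstituted enol triflate, the C6 centre being given up on purpose while C4 is untouched.

Step 7
Reactants: 12 ring A enol triflate; 13 methyl vinyl ketone
Product: 14 (3R)-3-(tert-butyldiphenylsilyloxy)-β-ionone
Conditions: Pd(OAc)2 (cat.), PPh3, Et3N, DMF, 70 °C
Reagents that add atoms: none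
Why: Heck reaction: oxidative addition of the enol triflate to zerovalent palladium, syn insertion of the enone and syn β-hydride elimination should deliver the E-dienone with the new C6–C7 bond.

Step 8
Reactants: 14 (3R)-3-(tert-butyldiphenylsilyloxy)-β-ionone
Product: 17 ring A C13 dienyne, via lithium enolate 15 (not isolated), via enol phosphate 16 (not isolated)
Conditions: LiN(i-Pr)2 (1.05 equiv), THF, −78 °C; ClP(O)(OEt)2, −78 °C to rt; LiN(i-Pr)2 (2.3 equiv), −78 °C to rt; aq. NH4Cl
Reagents that add atoms: none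
Why: Methyl ketone to terminal alkyne conversion through an enol phosphate: kinetic deprotonation of the methyl group, O-phosphorylation and base-induced E2 loss of diethyl phosphate give the acetylide, which is protonated on work-up.

Step 9
Reactants: 17 ring A C13 dienyne; 6 (E)-(4-bromobut-3-en-1-yn-1-yl)trimethylsilane
Product: 19 ring A C18 silylated polyenyne, via ring A C14 alkenylalane 18 (not isolated)
Conditions: Me3Al (2 equiv), Cp2ZrCl2 (0.2 equiv), ClCH2CH2Cl, rt; volatiles removed; 6, ZnCl2 (1 equiv), Pd(PPh3)4 (cat.), THF, rt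
Reagents that add atoms: trimethylaluminium, C[Al](C)C
Why: Zirconium-catalysed syn-methylalumination of the terminal alkyne (Negishi carboalumination) fixes C9=C10 as E with the new methyl on C9, and the palladium- and zinc-mediated Negishi coupling with the E-bromoenyne then forms C10–C11 with retention at both partners.

Step 10
Reactants: 19 ring A C18 silylated polyenyne
Product: 20 ring A C18 polyenyne
Conditions: K2CO3, MeOH–THF, rt
Reagents that add atoms: none
Why: Base-catalysed methanolysis of the alkynyl C–Si bond (protodesilylation) frees the terminal alkyne while the bulky silyl ether stays in place.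

**Ring B half**

Step 11
Reactants: 21 α-ionone (racemic)
Product: 22 α-ionone ethylene acetal (racemic)
Conditions: Me3SiOCH2CH2OSiMe3, Me3SiOTf (cat.), CH2Cl2, −78 °C
Reagents that add atoms: 1,2-bis(trimethylsilyloxy)ethane, C[Si](C)(C)OCCO[Si](C)(C)C
Why: Noyori acetalisation under aprotic silyl triflate catalysis at low temperature converts the enone into its dioxolane without moving either double bond.

Step 12
Reactants: 22 α-ionone ethylene acetal
Product: 23 3-oxo-α-ionone ethylene acetal (racemic)
Conditions: t-BuOOH (70% aq.), Rh2(cap)4 (cat., cap = caprolactamate), K2CO3 (0.5 equiv), CH2Cl2, rt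
Reagents that add atoms: tert-butyl hydroperoxide, CC(C)(C)OO
Why: Radical allylic oxidation: the tert-butylperoxyl radical abstracts hydrogen from the ring methylene C3 next to the trisubstituted alkene and the mixed peroxide collapses to the enone, whereas the hindered tertiary C6–H cannot lead to a ketone.

Step 13
Reactants: 23 3-oxo-α-ionone ethylene acetal
Product: 25 rac-trans-3-hydroxy-α-ionone, via hydroxy acetal 24 (not isolated)
Conditions: LiBH(s-Bu)3, THF, −78 °C; H2O; then PPTS (cat.), acetone–H2O, rt; chromatography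
Reagents that add atoms: water, O
Why: 1,2-Hydride reduction of the β-methyl enone followed by acetal hydrolysis: the bulky borohydride should enter anti to the pseudo-axial C1 methyl group, which places the new hydroxyl pseudo-axial and trans to the C6 side chain, and any cis epimer is removed by chromatography.

Step 14
Reactants: 25 rac-trans-3-hydroxy-α-ionone
Product: 26 (3R,6R)-3-hydroxy-α-ionone
Conditions: lipase PS (Burkholderia cepacia), vinyl acetate, t-BuOMe, 30 °C, run slightly past half conversion; chromatography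
Reagents that add atoms: none
Why: Lipase-catalysed kinetic resolution (enantioselective transesterification): the enzyme should acetylate the (3S,6S)-alcohol and leave the (3R,6R)-alcohol, whose enantiomeric purity rises as conversion passes one half.

Step 15
Reactants: 26 (3R,6R)-3-hydroxy-α-ionone
Product: 27 (3R,6R)-3-(triethylsilyloxy)-α-ionone
Conditions: Et3SiCl, imidazole, CH2Cl2, 0 °C
Reagents that add atoms: chlorotriethylsilane, CC[Si](Cl)(CC)CC
Why: Silylation of the allylic alcohol under mild base gives a triethylsilyl ether that survives amide bases and trimethylaluminium but is far more labile to fluoride than the tert-butyldiphenylsilyl ether of ring A.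

Step 16
Reactants: 27 (3R,6R)-3-(triethylsilyloxy)-α-ionone
Product: 30 ring B C13 dienyne, via lithium enolate 28 (not isolated), via enol phosphate 29 (not isolated)
Conditions: LiN(i-Pr)2 (1.05 equiv), THF, −78 °C; ClP(O)(OEt)2, −78 °C to rt; LiN(i-Pr)2 (2.2 equiv), −78 °C to rt; aq. NH4Cl
Reagents that add atoms: none
Why: The same methyl ketone to alkyne conversion through an enol phosphate as in step 8; deprotonation at −78 °C takes the methyl hydrogen kinetically, which should leave the γ-hydrogen at C6 and hence the 6R centre untouched.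

Step 17
Reactants: 30 ring B C13 dienyne; 6 (E)-(4-bromobut-3-en-1-yn-1-yl)trimethylsilane
Product: 32 ring B C18 silylated polyenyne, via ring B C14 alkenylalane 31 (not isolated)
Conditions: Me3Al (2 equiv), Cp2ZrCl2 (0.2 equiv), ClCH2CH2Cl, rt; volatiles removed; 6, ZnCl2 (1 equiv), Pd(PPh3)4 (cat.), THF, rt
Reagents that add atoms: trimethylaluminium, C[Al](C)C
Why: Negishi carboalumination followed by Negishi alkenyl–alkenyl coupling as in step 9: syn addition of Me–Al sets C9'=C10' as E and the E-bromoenyne brings C11'=C12' with retention.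

Step 18
Reactants: 32 ring B C18 silylated polyenyne
Product: 33 ring B C18 polyenyne
Conditions: K2CO3 (cat.), MeOH–THF, 0 °C to rt
Reagents that add atoms: none
Why: Protodesilylation of the alkynylsilane by catalytic methoxide; a secondary triethylsilyl ether should be stable under these brief conditions.

**Union and end game**

Step 19
Reactants: 20 ring A C18 polyenyne; 2 (E)-1-bromo-2-iodoethene; 33 ring B C18 polyenyne
Product: 37 lutein 3-O-tert-butyldiphenylsilyl 3'-O-triethylsilyl ether, via ring A C19 alkenylalane 34 (not isolated), via ring A bromopolyene 35 (not isolated), via ring B C19 alkenylalane 36 (not isolated)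
Conditions: 20, Me3Al (2 equiv), Cp2ZrCl2 (0.2 equiv), ClCH2CH2Cl, rt; volatiles removed; THF, ZnCl2, Pd(PPh3)4 (cat.), 2 (1.0 equiv), 0 °C to rt; then alane from 33 (Me3Al, Cp2ZrCl2, ClCH2CH2Cl, rt; volatiles removed; THF), ZnCl2, rt; argon, dark
Reagents that add atoms: trimethylaluminium, C[Al](C)C
Why: Cp2ZrCl2 and Me3Al form a bridged Zr–Al methyl species that adds methyl and metal syn across each terminal alkyne (C13≡C14 of 20, C13'≡C14' of 33) with the methyl on the internal carbon, so alanes 34 and 36 carry E-trisubstituted alkenes and the new C13–C20 and C13'–C20' bonds. ZnCl2 passes each alkenyl group from aluminium to zinc and on to the alkenylpalladium halide formed by oxidative addition of zerovalent palladium, and reductive elimination forms C14–C15 and then C15'–C14' with retention at every alkene. The closest known reaction type is the zirconium-catalysed alkyne carboalumination followed by palladium-catalysed Negishi alkenyl–alkenyl coupling with an (E)-1,2-dihaloethene as two-carbon linchpin. No ring closes and no stereocentre is made; C3, C3' and C6' are distant spectators and the silyl ethers should not react with Me3Al. The step needs syn addition with aluminium on the terminal carbon, which the conjugated terminal alkyne secures, and reaction at iodide before bromide, which rests on the much faster oxidative addition into C–I and on adding 34 first at 0 °C without excess. Removal of free Me3Al before each coupling keeps methyl transfer to the halide from competing.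

Step 20
Reactants: 37 lutein 3-O-tert-butyldiphenylsilyl 3'-O-triethylsilyl ether
Product: 38 lutein 3-O-tert-butyldiphenylsilyl ether
Conditions: HF·pyridine, excess pyridine, THF, 0 °C; argon, dark
Reagents that add atoms: none
Why: Fluoride-mediated silyl ether cleavage under pyridine buffering removes the small triethylsilyl group much faster than the bulky tert-butyldiphenylsilyl group and avoids the acidity that would ionise the allylic C3'–O bond.

Step 21
Reactants: 38 lutein 3-O-tert-butyldiphenylsilyl ether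
Product: 39 lutein 3-O-tert-butyldiphenylsilyl ether 3'-O-myristate
Conditions: myristoyl chloride, pyridine, DMAP (cat.), CH2Cl2, 0 °C to rt; dark
Reagents that add atoms: tetradecanoyl chloride, CCCCCCCCCCCCCC(=O)Cl
Why: DMAP-catalysed acylation with an acid chloride (nucleophilic acyl substitution) esterifies the only free hydroxyl, O3', with retention at C3'.

Step 22
Reactants: 39 lutein 3-O-tert-butyldiphenylsilyl ether 3'-O-myristate
Product: 40 lutein 3'-O-myristate
Conditions: Bu4NF, AcOH (1:1), THF, rt; dark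
Reagents that add atoms: none
Why: Fluoride-induced desilylation with acetic acid buffering should free O3 without cleaving the allylic myristate or isomerising the polyene.

Step 23
Reactants: 40 lutein 3'-O-myristate
Product: 41 lutein 3-O-palmitate 3'-O-myristate (target)
Conditions: palmitoyl chloride, pyridine, DMAP (cat.), CH2Cl2, 0 °C to rt; dark
Reagents that add atoms: hexadecanoyl chloride, CCCCCCCCCCCCCCCC(=O)Cl
Why: DMAP-catalysed acylation of the remaining secondary alcohol with the acid chloride completes the mixed diester with retention at C3.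

**Compound list**

1 | acetylene | C#C | starting material
2 | (E)-1-bromo-2-iodoethene | Br/C=C/I | intermediate
3 | ethynyltrimethylsilane | C#C[Si](C)(C)C | starting material
4 | lithium (trimethylsilyl)acetylide | [Li]C#C[Si](C)(C)C | intermediate
5 | bromo[(trimethylsilyl)ethynyl]zinc | Br[Zn]C#C[Si](C)(C)C | intermediate
6 | (E)-(4-bromobut-3-en-1-yn-1-yl)trimethylsilane | C[Si](C)(C)C#C/C=C/Br | intermediate
7 | ketoisophorone (2,6,6-trimethylcyclohex-2-ene-1,4-dione) | CC1=CC(=O)CC(C)(C)C1=O | starting material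
8 | (6R)-levodione, (6R)-2,2,6-trimethylcyclohexane-1,4-dione | C[C@@H]1CC(=O)CC(C)(C)C1=O | intermediate
9 | (4R,6R)-actinol, (4R,6R)-4-hydroxy-2,2,6-trimethylcyclohexan-1-one | C[C@@H]1C[C@@H](O)CC(C)(C)C1=O | intermediate
10 | (4R,6R)-4-(tert-butyldiphenylsilyloxy)-2,2,6-trimethylcyclohexan-1-one | C[C@@H]1C[C@@H](O[Si](c2ccccc2)(c2ccccc2)C(C)(C)C)CC(C)(C)C1=O | intermediate
11 | lithium (4R)-4-(tert-butyldiphenylsilyloxy)-2,6,6-trimethylcyclohex-1-en-1-olate (lithium enolate of 10) | CC(C)(C)[Si](c2ccccc2)(c2ccccc2)O[C@@H]1CC(C)=C(O[Li])C(C)(C)C1 | intermediate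
12 | (4R)-4-(tert-butyldiphenylsilyloxy)-2,6,6-trimethylcyclohex-1-en-1-yl trifluoromethanesulfonate (ring A enol triflate) | CC(C)(C)[Si](c2ccccc2)(c2ccccc2)O[C@@H]1CC(C)=C(OS(=O)(=O)C(F)(F)F)C(C)(C)C1 | intermediate
13 | methyl vinyl ketone (but-3-en-2-one) | C=CC(C)=O | starting material
14 | (3R)-3-(tert-butyldiphenylsilyloxy)-β-ionone, (E)-4-[(4R)-4-(tert-butyldiphenylsilyloxy)-2,6,6-trimethylcyclohex-1-en-1-yl]but-3-en-2-one | CC(C)(C)[Si](c2ccccc2)(c2ccccc2)O[C@@H]1CC(C)=C(/C=C/C(C)=O)C(C)(C)C1 | intermediate
15 | lithium enolate of 14 (methyl-side dienolate) | CC(C)(C)[Si](c2ccccc2)(c2ccccc2)O[C@@H]1CC(C)=C(/C=C/C(=C)O[Li])C(C)(C)C1 | intermediate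
16 | diethyl (3E)-4-[(4R)-4-(tert-butyldiphenylsilyloxy)-2,6,6-trimethylcyclohex-1-en-1-yl]buta-1,3-dien-2-yl phosphate (enol phosphate of 14) | CC(C)(C)[Si](c2ccccc2)(c2ccccc2)O[C@@H]1CC(C)=C(/C=C/C(=C)OP(=O)(OCC)OCC)C(C)(C)C1 | intermediate
17 | ring A C13 dienyne, tert-butyl{[(1R)-4-[(1E)-but-1-en-3-yn-1-yl]-3,5,5-trimethylcyclohex-3-en-1-yl]oxy}diphenylsilane | CC(C)(C)[Si](c2ccccc2)(c2ccccc2)O[C@@H]1CC(C)=C(/C=C/C#C)C(C)(C)C1 | intermediate
18 | ring A C14 alkenylalane, dimethyl[(1E,3E)-2-methyl-4-(ring A)buta-1,3-dien-1-yl]alane | CC(C)(C)[Si](c2ccccc2)(c2ccccc2)O[C@@H]1CC(C)=C(/C=C/C(C)=C/[Al](C)C)C(C)(C)C1 | intermediate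
19 | ring A C18 silylated polyenyne, tert-butyl{[(1R)-3,5,5-trimethyl-4-[(1E,3E,5E)-3-methyl-8-(trimethylsilyl)octa-1,3,5-trien-7-yn-1-yl]cyclohex-3-en-1-yl]oxy}diphenylsilane | CC(C)(C)[Si](c2ccccc2)(c2ccccc2)O[C@@H]1CC(C)=C(/C=C/C(C)=C/C=C/C#C[Si](C)(C)C)C(C)(C)C1 | intermediate
20 | ring A C18 polyenyne, tert-butyl{[(1R)-3,5,5-trimethyl-4-[(1E,3E,5E)-3-methylocta-1,3,5-trien-7-yn-1-yl]cyclohex-3-en-1-yl]oxy}diphenylsilane | CC(C)(C)[Si](c2ccccc2)(c2ccccc2)O[C@@H]1CC(C)=C(/C=C/C(C)=C/C=C/C#C)C(C)(C)C1 | intermediate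
21 | α-ionone (racemic) | CC(=O)/C=C/C1C(C)=CCCC1(C)C | starting material
22 | α-ionone ethylene acetal (racemic), 2-methyl-2-[(E)-2-(2,6,6-trimethylcyclohex-2-en-1-yl)ethenyl]-1,3-dioxolane | CC1(/C=C/C2C(C)=CCCC2(C)C)OCCO1 | intermediate
23 | 3-oxo-α-ionone ethylene acetal (racemic), 3,5,5-trimethyl-4-[(E)-2-(2-methyl-1,3-dioxolan-2-yl)ethenyl]cyclohex-2-en-1-one | CC1(/C=C/C2C(C)=CC(=O)CC2(C)C)OCCO1 | intermediate
24 | rac-trans-3-hydroxy-α-ionone ethylene acetal, (3R*,6R*) (racemate, one enantiomer drawn) | CC1(/C=C/[C@H]2C(C)=C[C@H](O)CC2(C)C)OCCO1 | intermediate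
25 | rac-trans-3-hydroxy-α-ionone, (3R*,6R*) (racemate, one enantiomer drawn) | CC(=O)/C=C/[C@H]1C(C)=C[C@H](O)CC1(C)C | intermediate
26 | (3R,6R)-3-hydroxy-α-ionone, (E)-4-[(1R,4R)-4-hydroxy-2,6,6-trimethylcyclohex-2-en-1-yl]but-3-en-2-one | CC(=O)/C=C/[C@H]1C(C)=C[C@H](O)CC1(C)C | intermediate
27 | (3R,6R)-3-(triethylsilyloxy)-α-ionone | CC(=O)/C=C/[C@H]1C(C)=C[C@H](O[Si](CC)(CC)CC)CC1(C)C | intermediate
28 | lithium enolate of 27 (methyl-side dienolate) | C=C(O[Li])/C=C/[C@H]1C(C)=C[C@H](O[Si](CC)(CC)CC)CC1(C)C | intermediate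
29 | diethyl (3E)-4-[(1R,4R)-2,6,6-trimethyl-4-(triethylsilyloxy)cyclohex-2-en-1-yl]buta-1,3-dien-2-yl phosphate (enol phosphate of 27) | C=C(OP(=O)(OCC)OCC)/C=C/[C@H]1C(C)=C[C@H](O[Si](CC)(CC)CC)CC1(C)C | intermediate
30 | ring B C13 dienyne, triethyl{[(1R,4R)-4-[(1E)-but-1-en-3-yn-1-yl]-3,5,5-trimethylcyclohex-2-en-1-yl]oxy}silane | C#C/C=C/[C@H]1C(C)=C[C@H](O[Si](CC)(CC)CC)CC1(C)C | intermediate
31 | ring B C14 alkenylalane, dimethyl[(1E,3E)-2-methyl-4-(ring B)buta-1,3-dien-1-yl]alane | C[Al](C)/C=C(C)/C=C/[C@H]1C(C)=C[C@H](O[Si](CC)(CC)CC)CC1(C)C | intermediate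
32 | ring B C18 silylated polyenyne, triethyl{[(1R,4R)-3,5,5-trimethyl-4-[(1E,3E,5E)-3-methyl-8-(trimethylsilyl)octa-1,3,5-trien-7-yn-1-yl]cyclohex-2-en-1-yl]oxy}silane | C[Si](C)(C)C#C/C=C/C=C(C)/C=C/[C@H]1C(C)=C[C@H](O[Si](CC)(CC)CC)CC1(C)C | intermediate
33 | ring B C18 polyenyne, triethyl{[(1R,4R)-3,5,5-trimethyl-4-[(1E,3E,5E)-3-methylocta-1,3,5-trien-7-yn-1-yl]cyclohex-2-en-1-yl]oxy}silane | C#C/C=C/C=C(C)/C=C/[C@H]1C(C)=C[C@H](O[Si](CC)(CC)CC)CC1(C)C | intermediate
34 | ring A C19 alkenylalane (dimethylalanyl on C14, methyl C20 on C13, 13E) | CC(C)(C)[Si](c2ccccc2)(c2ccccc2)O[C@@H]1CC(C)=C(/C=C/C(C)=C/C=C/C(C)=C/[Al](C)C)C(C)(C)C1 | intermediate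
35 | ring A bromopolyene (C21, bromine on C15', all-E) | CC(C)(C)[Si](c2ccccc2)(c2ccccc2)O[C@@H]1CC(C)=C(/C=C/C(C)=C/C=C/C(C)=C/C=C/Br)C(C)(C)C1 | intermediate
36 | ring B C19 alkenylalane (dimethylalanyl on C14', methyl C20' on C13', 13'E) | C[Al](C)/C=C(C)/C=C/C=C(C)/C=C/[C@H]1C(C)=C[C@H](O[Si](CC)(CC)CC)CC1(C)C | intermediate
37 | lutein 3-O-tert-butyldiphenylsilyl 3'-O-triethylsilyl ether, (3R,3'R,6'R), all-E | CC(C)(C)[Si](c3ccccc3)(c3ccccc3)O[C@@H]1CC(C)=C(/C=C/C(C)=C/C=C/C(C)=C/C=C/C=C(C)/C=C/C=C(C)/C=C/[C@H]2C(C)=C[C@H](O[Si](CC)(CC)CC)CC2(C)C)C(C)(C)C1 | intermediate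
38 | lutein 3-O-tert-butyldiphenylsilyl ether (free 3'-OH) | CC(C)(C)[Si](c3ccccc3)(c3ccccc3)O[C@@H]1CC(C)=C(/C=C/C(C)=C/C=C/C(C)=C/C=C/C=C(C)/C=C/C=C(C)/C=C/[C@H]2C(C)=C[C@H](O)CC2(C)C)C(C)(C)C1 | intermediate
39 | lutein 3-O-tert-butyldiphenylsilyl ether 3'-O-myristate | CC(C)(C)[Si](c3ccccc3)(c3ccccc3)O[C@@H]1CC(C)=C(/C=C/C(C)=C/C=C/C(C)=C/C=C/C=C(C)/C=C/C=C(C)/C=C/[C@H]2C(C)=C[C@H](OC(=O)CCCCCCCCCCCCC)CC2(C)C)C(C)(C)C1 | intermediate
40 | lutein 3'-O-myristate (free 3-OH) | O[C@@H]1CC(C)=C(/C=C/C(C)=C/C=C/C(C)=C/C=C/C=C(C)/C=C/C=C(C)/C=C/[C@H]2C(C)=C[C@H](OC(=O)CCCCCCCCCCCCC)CC2(C)C)C(C)(C)C1 | intermediate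
41 | lutein 3-O-palmitate 3'-O-myristate, (3R,3'R,6'R), all-E | CCCCCCCCCCCCCCCC(=O)O[C@@H]1CC(C)=C(/C=C/C(C)=C/C=C/C(C)=C/C=C/C=C(C)/C=C/C=C(C)/C=C/[C@H]2C(C)=C[C@H](OC(=O)CCCCCCCCCCCCC)CC2(C)C)C(C)(C)C1 | target

**Count and risks**

Total: 23 steps. Longest linear sequence: 13 steps (steps 11–18, then 19–23; the ring A branch, steps 3–10 then 19–23, is equally long).

Step 14. The enzyme may acylate the hindered pseudo-axial allylic alcohol too slowly, with too little enantiodiscrimination, or with the opposite preference. The fallback is a classical resolution through diastereomeric esters. Starting from 25, esterification with (2S)-methoxy(phenyl)acetic acid (DCC, DMAP cat., CH2Cl2, 0 °C) would give the (3R,6R)-ester F1 and the (3S,6S)-ester F2. These are diastereomers and would be separated by chromatography or crystallisation. Methanolysis of F1 (K2CO3, MeOH, 0 °C) comes back to the route at 26.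

Step 16. With excess amide base the doubly allylic C6–H may be removed, which would erode the 6R centre or shift the ring double bond into conjugation. The fallback replaces the elimination chemistry by olefinations. From 27, a Horner–Wadsworth–Emmons reaction with diethyl cyanomethylphosphonate (NaH, THF, 0 °C to rt) would give the C15 dienenitrile F3, the minor 9Z isomer being removed by chromatography. Reduction with i-Bu2AlH (CH2Cl2, −78 °C; aqueous tartrate work-up) would give the C15 dienal F4. A second Horner–Wadsworth–Emmons reaction with diethyl (3-trimethylsilylprop-2-ynyl)phosphonate (LiN(SiMe3)2, THF, −78 to 0 °C) rejoins the route at 32, so that 30 and step 17 are by-passed.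

Step 19. The two alkenyl transfers may not stay in order (double coupling of the first alane at both halide ends, homocoupling), or alkene geometry may erode while two alanes and zinc salts share one flask. The fallback uses isolated iodides and Stille couplings. Alane 34, made from 20 as before, would be quenched with I2 (THF, −30 °C) to the ring A alkenyl iodide F5. Stille coupling of F5 with an excess of (E)-1,2-bis(tributylstannyl)ethene (Pd2(dba)3, AsPh3, NMP, rt) would give the ring A stannyl hexaene F6. Alane 36, made from 33, would be iodinated in the same way to the ring B alkenyl iodide F7. Stille coupling of F6 with F7 under the same catalyst comes back to the route at 37. The methyl groups C20 and C20' and the bonds around the central ethene are still made from the same two alkynes and a C2 unit.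

**Further compounds**

F1 | step 14 | (1R,4R)-3,5,5-trimethyl-4-[(1E)-3-oxobut-1-en-1-yl]cyclohex-2-en-1-yl (2S)-methoxy(phenyl)acetate | CC(=O)/C=C/[C@H]1C(C)=C[C@H](OC(=O)[C@@H](OC)c2ccccc2)CC1(C)C
F2 | step 14 | (1S,4S)-3,5,5-trimethyl-4-[(1E)-3-oxobut-1-en-1-yl]cyclohex-2-en-1-yl (2S)-methoxy(phenyl)acetate | CC(=O)/C=C/[C@@H]1C(C)=C[C@@H](OC(=O)[C@@H](OC)c2ccccc2)CC1(C)C
F3 | step 16 | (2E,4E)-3-methyl-5-[(1R,4R)-2,6,6-trimethyl-4-(triethylsilyloxy)cyclohex-2-en-1-yl]penta-2,4-dienenitrile | N#C/C=C(C)/C=C/[C@H]1C(C)=C[C@H](O[Si](CC)(CC)CC)CC1(C)C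
F4 | step 16 | (2E,4E)-3-methyl-5-[(1R,4R)-2,6,6-trimethyl-4-(triethylsilyloxy)cyclohex-2-en-1-yl]penta-2,4-dienal | O=C/C=C(C)/C=C/[C@H]1C(C)=C[C@H](O[Si](CC)(CC)CC)CC1(C)C
F5 | step 19 | ring A alkenyl iodide (iodine on C14, 13E) | CC(C)(C)[Si](c2ccccc2)(c2ccccc2)O[C@@H]1CC(C)=C(/C=C/C(C)=C/C=C/C(C)=C/I)C(C)(C)C1
F6 | step 19 | ring A stannyl hexaene (tributylstannyl on C15', all-E) | CC(C)(C)[Si](c2ccccc2)(c2ccccc2)O[C@@H]1CC(C)=C(/C=C/C(C)=C/C=C/C(C)=C/C=C/[Sn](CCCC)(CCCC)CCCC)C(C)(C)C1
F7 | step 19 | ring B alkenyl iodide (iodine on C14', 13'E) | I/C=C(C)/C=C/C=C(C)/C=C/[C@H]1C(C)=C[C@H](O[Si](CC)(CC)CC)CC1(C)C
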